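**Strategy**

The pyranone (ring C) is taken apart around its carbonyl carbon: C4 lies isolated between C4a of ring A and C3, while O1 is carried by C8a, the ring-A carbon next to C4a. A palladium-catalysed three-component union of an ortho-iodophenol, carbon monoxide and a terminal arylacetylene therefore forges C4a–C4, C4–C3 and O1–C2 and closes ring C in one operation, the ring fusion being fixed beforehand by the iodine (C4a) and the free hydroxyl (C8a). The precursors are 3-benzyloxy-2-iodo-5,6-dimethoxyphenol (benzyl masks the future 5-OH) and 1,5-dibenzyloxy-2-ethynyl-4-methoxybenzene. C3 oxygenation, methylation and one hydrogenolysis finish the achiral target.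

Key step: step 10

Remark on the chemistry: the target has no stereocentre, and 3-benzyloxy-4-methoxybenzaldehyde (O-benzylisovanillin) is taken as a purchasable compound.

**Route**

Step 1
Reactants: 1 3-hydroxy-4,5-dimethoxybenzaldehyde
Product: 2 5-formyl-2,3-dimethoxyphenyl N,N-diethylcarbamate
Conditions: Et2NCOCl, K2CO3, MeCN, reflux
Reagents that add atoms: N,N-diethylcarbamoyl chloride, CCN(CC)C(Cl)=O
Why: O-carbamoylation of the phenoxide (acyl substitution at the carbamoyl chloride) leaves the aldehyde untouched and installs the group that will later direct metalation.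

Step 2
Reactants: 2 5-formyl-2,3-dimethoxyphenyl N,N-diethylcarbamate
Product: 4 5-hydroxy-2,3-dimethoxyphenyl N,N-diethylcarbamate, via aryl formate 3 (not isolated)
Conditions: mCPBA, CH2Cl2, 0 °C to rt; then cat. K2CO3, MeOH, rt
Reagents that add atoms: 3-chloroperoxybenzoic acid (mCPBA), O=C(OO)c1cccc(Cl)c1
Why: Baeyer–Villiger oxidation in which the electron-rich aryl group (para-methoxy) migrates in preference to hydride to give formate 3, which catalytic K2CO3 in MeOH transesterifies while the N,N-diethylcarbamate, inert to mild base, stays in place.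

Step 3
Reactants: 4 5-hydroxy-2,3-dimethoxyphenyl N,N-diethylcarbamate
Product: 5 5-benzyloxy-2,3-dimethoxyphenyl N,N-diethylcarbamate
Conditions: BnBr, K2CO3, DMF, rt
Reagents that add atoms: benzyl bromide, BrCc1ccccc1
Why: Williamson ether synthesis on the only free phenol, under conditions to which the carbamate is stable.

Step 4
Reactants: 5 5-benzyloxy-2,3-dimethoxyphenyl N,N-diethylcarbamate
Product: 7 3-benzyloxy-2-iodo-5,6-dimethoxyphenyl N,N-diethylcarbamate, via aryllithium 6 (not isolated)
Conditions: s-BuLi (1.1 equiv), TMEDA, THF, −78 °C; then I2, THF, −78 °C; aq Na2S2O3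
Reagents that add atoms: iodine, II
Why: Directed ortho-metalation, in which the O-carbamate is the strongest director on the ring and its only free ortho position also lies ortho to the benzyloxy group, so lithiation should occur between these two oxygens and iodine should trap the aryllithium at −78 °C before an anionic ortho-Fries shift can start.

Step 5
Reactants: 7 3-benzyloxy-2-iodo-5,6-dimethoxyphenyl N,N-diethylcarbamate
Product: 8 3-benzyloxy-2-iodo-5,6-dimethoxyphenol
Conditions: NaOH, EtOH/H2O (degassed), reflux; then aq HCl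
Reagents that add atoms: none
Why: Base hydrolysis of the aryl carbamate (hydroxide attack at the carbonyl with expulsion of the phenoxide) frees the C8a hydroxyl, while the aryl iodide and the benzyl and methyl ethers are inert to ethanolic NaOH.

Step 6
Reactants: 9 3-benzyloxy-4-methoxybenzaldehyde
Product: 11 3-benzyloxy-4-methoxyphenol, via formate 10 (not isolated)
Conditions: mCPBA, CH2Cl2, 0 °C to rt; then cat. K2CO3, MeOH, rt
Reagents that add atoms: 3-chloroperoxybenzoic acid (mCPBA), O=C(OO)c1cccc(Cl)c1
Why: Baeyer–Villiger oxidation with migration of the para-methoxy-activated aryl group, followed by mild methanolysis of the formate.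

Step 7
Reactants: 11 3-benzyloxy-4-methoxyphenol
Product: 12 2,4-dibenzyloxy-1-methoxybenzene
Conditions: BnBr, K2CO3, DMF, rt
Reagents that add atoms: benzyl bromide, BrCc1ccccc1
Why: Williamson ether synthesis on the single phenol.

Step 8
Reactants: 12 2,4-dibenzyloxy-1-methoxybenzene
Product: 14 2,4-dibenzyloxy-5-methoxybenzaldehyde, via iminium salt 13 (not isolated)
Conditions: POCl3, DMF, 0 to 70 °C; then aq NaOAc
Reagents that add atoms: N,N-dimethylformamide, CN(C)C=O; water, O
Why: Vilsmeier–Haack formylation should take place at C5, which is para to one benzyloxy group and ortho to the other and far less hindered than the position between them, and the iminium salt is hydrolysed on aqueous work-up.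

Step 9
Reactants: 14 2,4-dibenzyloxy-5-methoxybenzaldehyde
Product: 15 1,5-dibenzyloxy-2-ethynyl-4-methoxybenzene
Conditions: dimethyl (1-diazo-2-oxopropyl)phosphonate, K2CO3, MeOH/THF, rt
Reagents that add atoms: dimethyl (1-diazo-2-oxopropyl)phosphonate (Ohira–Bestmann reagent), CC(=O)C(=[N+]=[N-])P(=O)(OC)OC
Why: Seyferth–Gilbert homologation in its Ohira–Bestmann form, in which the diazomethylphosphonate anion released by methanolysis olefinates the aldehyde and loss of N2 with a 1,2-hydrogen shift gives the terminal alkyne under base mild enough for the benzyl ethers.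

Step 10
Reactants: 8 3-benzyloxy-2-iodo-5,6-dimethoxyphenol; 15 1,5-dibenzyloxy-2-ethynyl-4-methoxybenzene; 16 carbon monoxide
Product: 19 5,2',4'-tribenzyloxy-7,8,5'-trimethoxyflavone, via ynone 17 (not isolated), via enaminone 18 (not isolated)
Conditions: PdCl2(dppf) (5 mol %), CO (20 bar), Et2NH, 120 °C, autoclave
Reagents that add atoms: none
Why: Zerovalent palladium, formed from PdCl2(dppf) under CO and amine, should add oxidatively to the C–I bond of 8, CO should insert to give an aroylpalladium species, and coupling with the amine-activated acetylide of 15 followed by reductive elimination should deliver the ortho-hydroxyaryl ynone 17 (bonds C4a–C4 and C4–C3). Diethylamine then adds to the ynone to give enaminone 18 (either double-bond geometry converges), and the C8a hydroxyl attacks the amine-bearing carbon and expels diethylamine (bond O1–C2), a 6-endo-trig addition–elimination that closes ring C. The closest known reaction type is the palladium-catalysed carbonylative Sonogashira coupling–cyclisation of ortho-iodophenols with terminal alkynes to flavones. No stereocentre is formed. The step needs carbonylation to outrun direct alkynylation (which would lead on to a 2-arylbenzofuran) and six-membered closure to outrun the 5-exo-dig closure to an aurone; CO pressure favours insertion, and passage through the enaminone, whose amine-bearing carbon is the only electrophilic site within reach of the phenol, secures the pyranone. The fusion is regiodefined before any ring exists, because iodine sits on C4a, the only free hydroxyl on C8a, and the C5 oxygen is benzylated.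

Step 11
Reactants: 19 5,2',4'-tribenzyloxy-7,8,5'-trimethoxyflavone
Product: 22 5,2',4'-tribenzyloxy-3-hydroxy-7,8,5'-trimethoxyflavone, via 3-lithioflavone 20 (not isolated), via boronate 21 (not isolated)
Conditions: LDA, THF, −78 °C; B(OMe)3, −78 to 0 °C; AcOH, 30% aq H2O2, 0 °C to rt
Reagents that add atoms: hydrogen peroxide, OO
Why: Deprotonation–borylation–oxidation, in which C3–H, the vinylic position next to the carbonyl of the 4-pyranone, is the most acidic C–H and should be removed by LDA at −78 °C without touching benzylic or aryl positions, after which borate trapping and peroxide-induced 1,2-migration from boron to oxygen give the flavonol.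

Step 12
Reactants: 22 5,2',4'-tribenzyloxy-3-hydroxy-7,8,5'-trimethoxyflavone
Product: 23 5,2',4'-tribenzyloxy-3,7,8,5'-tetramethoxyflavone
Conditions: MeI, K2CO3, acetone, reflux
Reagents that add atoms: iodomethane, CI
Why: Williamson O-methylation of the acidic 3-hydroxyl, the only free hydroxyl in the molecule.

Step 13
Reactants: 23 5,2',4'-tribenzyloxy-3,7,8,5'-tetramethoxyflavone
Product: 24 5,2',4'-trihydroxy-3,7,8,5'-tetramethoxyflavone
Conditions: H2 (1 atm), 10% Pd/C, EtOAc/MeOH, rt
Reagents that add atoms: none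
Why: Catalytic hydrogenolysis should cleave all three benzyl aryl ethers in one operation, while the aryl methyl ethers and the tetrasubstituted C2=C3 bond of the vinylogous ester resist hydrogen at ambient pressure.

**Compound list**

1 | 3-hydroxy-4,5-dimethoxybenzaldehyde | COc1cc(C=O)cc(O)c1OC | starting material
2 | 5-formyl-2,3-dimethoxyphenyl N,N-diethylcarbamate | CCN(CC)C(=O)Oc1cc(C=O)cc(OC)c1OC | intermediate
3 | 5-formyloxy-2,3-dimethoxyphenyl N,N-diethylcarbamate (aryl formate) | CCN(CC)C(=O)Oc1cc(OC=O)cc(OC)c1OC | intermediate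
4 | 5-hydroxy-2,3-dimethoxyphenyl N,N-diethylcarbamate | CCN(CC)C(=O)Oc1cc(O)cc(OC)c1OC | intermediate
5 | 5-benzyloxy-2,3-dimethoxyphenyl N,N-diethylcarbamate | CCN(CC)C(=O)Oc1cc(OCc2ccccc2)cc(OC)c1OC | intermediate
6 | [6-benzyloxy-2-(diethylcarbamoyloxy)-3,4-dimethoxyphenyl]lithium | CCN(CC)C(=O)Oc1c([Li])c(OCc2ccccc2)cc(OC)c1OC | intermediate
7 | 3-benzyloxy-2-iodo-5,6-dimethoxyphenyl N,N-diethylcarbamate | CCN(CC)C(=O)Oc1c(I)c(OCc2ccccc2)cc(OC)c1OC | intermediate
8 | 3-benzyloxy-2-iodo-5,6-dimethoxyphenol | COc1cc(OCc2ccccc2)c(I)c(O)c1OC | intermediate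
9 | 3-benzyloxy-4-methoxybenzaldehyde | COc1ccc(C=O)cc1OCc1ccccc1 | starting material
10 | 3-benzyloxy-4-methoxyphenyl formate | COc1ccc(OC=O)cc1OCc1ccccc1 | intermediate
11 | 3-benzyloxy-4-methoxyphenol | COc1ccc(O)cc1OCc1ccccc1 | intermediate
12 | 2,4-dibenzyloxy-1-methoxybenzene | COc1ccc(OCc2ccccc2)cc1OCc1ccccc1 | intermediate
13 | N-[(2,4-dibenzyloxy-5-methoxyphenyl)methylidene]-N-methylmethanaminium dichlorophosphate | COc1cc(C=[N+](C)C)c(OCc2ccccc2)cc1OCc1ccccc1.[O-]P(Cl)(Cl)=O | intermediate
14 | 2,4-dibenzyloxy-5-methoxybenzaldehyde | COc1cc(C=O)c(OCc2ccccc2)cc1OCc1ccccc1 | intermediate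
15 | 1,5-dibenzyloxy-2-ethynyl-4-methoxybenzene | C#Cc1cc(OC)c(OCc2ccccc2)cc1OCc1ccccc1 | intermediate
16 | carbon monoxide | [C-]#[O+] | starting material
17 | 1-(6-benzyloxy-2-hydroxy-3,4-dimethoxyphenyl)-3-(2,4-dibenzyloxy-5-methoxyphenyl)prop-2-yn-1-one | COc1cc(OCc2ccccc2)c(C(=O)C#Cc2cc(OC)c(OCc3ccccc3)cc2OCc2ccccc2)c(O)c1OC | intermediate
18 | (E)-1-(6-benzyloxy-2-hydroxy-3,4-dimethoxyphenyl)-3-(2,4-dibenzyloxy-5-methoxyphenyl)-3-(diethylamino)prop-2-en-1-one | COc1cc(OCc2ccccc2)c(C(=O)/C=C(/N(CC)CC)c2cc(OC)c(OCc3ccccc3)cc2OCc2ccccc2)c(O)c1OC | intermediate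
19 | 5-benzyloxy-2-(2,4-dibenzyloxy-5-methoxyphenyl)-7,8-dimethoxy-4H-chromen-4-one (5,2',4'-tribenzyloxy-7,8,5'-trimethoxyflavone) | COc1cc(-c2cc(=O)c3c(OCc4ccccc4)cc(OC)c(OC)c3o2)c(OCc2ccccc2)cc1OCc1ccccc1 | intermediate
20 | [5-benzyloxy-2-(2,4-dibenzyloxy-5-methoxyphenyl)-7,8-dimethoxy-4-oxo-4H-chromen-3-yl]lithium | COc1cc(-c2oc3c(OC)c(OC)cc(OCc4ccccc4)c3c(=O)c2[Li])c(OCc2ccccc2)cc1OCc1ccccc1 | intermediate
21 | dimethyl [5-benzyloxy-2-(2,4-dibenzyloxy-5-methoxyphenyl)-7,8-dimethoxy-4-oxo-4H-chromen-3-yl]boronate | COc1cc(-c2oc3c(OC)c(OC)cc(OCc4ccccc4)c3c(=O)c2B(OC)OC)c(OCc2ccccc2)cc1OCc1ccccc1 | intermediate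
22 | 5-benzyloxy-2-(2,4-dibenzyloxy-5-methoxyphenyl)-3-hydroxy-7,8-dimethoxy-4H-chromen-4-one | COc1cc(-c2oc3c(OC)c(OC)cc(OCc4ccccc4)c3c(=O)c2O)c(OCc2ccccc2)cc1OCc1ccccc1 | intermediate
23 | 5-benzyloxy-2-(2,4-dibenzyloxy-5-methoxyphenyl)-3,7,8-trimethoxy-4H-chromen-4-one | COc1cc(-c2oc3c(OC)c(OC)cc(OCc4ccccc4)c3c(=O)c2OC)c(OCc2ccccc2)cc1OCc1ccccc1 | intermediate
24 | 5,2',4'-trihydroxy-3,7,8,5'-tetramethoxyflavone (2-(2,4-dihydroxy-5-methoxyphenyl)-5-hydroxy-3,7,8-trimethoxy-4H-chromen-4-one) | COc1cc(-c2oc3c(OC)c(OC)cc(O)c3c(=O)c2OC)c(O)cc1O | target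

**Step count**

Total step count: 13. Longest linear sequence: 9 steps (steps 1–5, then 10–13); the ring-B branch (steps 6–9) joins at step 10.

**Steps most likely to fail**

1. Step 10 (carbonylative annulation). Direct alkynylation without CO uptake, aminocarbonylation of the aroylpalladium species by diethylamine, five-membered closure, or slow oxidative addition at the doubly ortho-substituted C–I bond may erode the step. The fallback builds ring C by the chalcone route without CO; it sets out from 8 (with 14 as partner) and comes back at 19. Iodophenol 8 would be coupled in a Stille reaction with tributyl(1-ethoxyvinyl)stannane (PdCl2(PPh3)2, dioxane, 100 °C) to the enol ether 3-benzyloxy-2-(1-ethoxyvinyl)-5,6-dimethoxyphenol F1, which aqueous HCl in the work-up would hydrolyse to 1-(6-benzyloxy-2-hydroxy-3,4-dimethoxyphenyl)ethanone F2. Claisen–Schmidt condensation of F2 with aldehyde 14 (KOH, EtOH, rt) would give (E)-1-(6-benzyloxy-2-hydroxy-3,4-dimethoxyphenyl)-3-(2,4-dibenzyloxy-5-methoxyphenyl)prop-2-en-1-one F3. Oxidative cyclisation of F3 (cat. I2, DMSO, 130 °C; any flavanone formed alongside converges under the same conditions) would return to flavone 19.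

2. Step 11 (C3 oxygenation). The 3-lithiated pyranone may open by β-elimination of the C8a phenoxide, metalation may be incomplete, or the boronate may be protonated before it is oxidised. The fallback replaces deprotonation by electrophilic oxidation; it sets out from 19 and comes back at 22. Flavone 19 would be epoxidised with dimethyldioxirane (acetone/CH2Cl2, 0 °C) to the racemic 5-benzyloxy-2-(2,4-dibenzyloxy-5-methoxyphenyl)-2,3-epoxy-7,8-dimethoxychroman-4-one F4 (oxirane cis-fused by necessity). Catalytic p-TsOH in CH2Cl2 would then open the oxirane and tautomerise the product to flavonol 22.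

3. Step 4 (directed metalation–iodination). Benzylic deprotonation of the benzyl ether by s-BuLi (followed by Wittig rearrangement) or anionic ortho-Fries migration of the carbamoyl group may compete with clean aryl lithiation. The fallback avoids a free aryllithium and an alkyllithium; it sets out from 5 and comes back at 7. Carbamate 5 would be metalated with LDA in the presence of TMSCl (THF, −78 °C, in situ trapping) to give 3-benzyloxy-5,6-dimethoxy-2-(trimethylsilyl)phenyl N,N-diethylcarbamate F5. Ipso-iododesilylation of F5 with ICl (CH2Cl2, −78 to 0 °C) would return to iodide 7.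

**Further compounds**

F1 | step 10 | 3-benzyloxy-2-(1-ethoxyvinyl)-5,6-dimethoxyphenol | COc1cc(OCc2ccccc2)c(C(=C)OCC)c(O)c1OC
F2 | step 10 | 1-(6-benzyloxy-2-hydroxy-3,4-dimethoxyphenyl)ethanone | COc1cc(OCc2ccccc2)c(C(C)=O)c(O)c1OC
F3 | step 10 | (E)-1-(6-benzyloxy-2-hydroxy-3,4-dimethoxyphenyl)-3-(2,4-dibenzyloxy-5-methoxyphenyl)prop-2-en-1-one | COc1cc(OCc2ccccc2)c(C(=O)/C=C/c2cc(OC)c(OCc3ccccc3)cc2OCc2ccccc2)c(O)c1OC
F4 | step 11 | racemic 5-benzyloxy-2-(2,4-dibenzyloxy-5-methoxyphenyl)-2,3-epoxy-7,8-dimethoxychroman-4-one (cis-fused oxirane) | COc1cc(C23OC2C(=O)c2c(OCc4ccccc4)cc(OC)c(OC)c2O3)c(OCc2ccccc2)cc1OCc1ccccc1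
F5 | step 4 | 3-benzyloxy-5,6-dimethoxy-2-(trimethylsilyl)phenyl N,N-diethylcarbamate | CCN(CC)C(=O)Oc1c([Si](C)(C)C)c(OCc2ccccc2)cc(OC)c1OC
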